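**Retrosynthetic overview**
- The target is disconnected at C2–C1′: the last step is an enantioselective Rh-catalysed 1,4-arylation that dearomatises the γ-pyrone ring of an unprotected 5,7-dihydroxy-8-prenylchromone with a 4-hydroxy-3-prenylphenylboronic acid, setting C2.
- The chromone comes from DMF-DMA annulation of a 2-hydroxy-3-prenylacetophenone whose other two OH groups are MOM-masked, so only the OH next to the prenyl group can become O1 (8- versus 6-prenyl control).
- That acetophenone comes from mono-C-prenylation of symmetric phloroacetophenone, then selective bis-MOM protection.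
- The boronic acid comes from ortho-C-prenylation of 4-bromophenol, then Pd borylation.
- Ring order: A and B rings are bought as aromatics; the C ring is built as an aromatic chromone (step 3) and dearomatised in the final step (step 6).

Assumption: the SMILES descriptor corresponds to (2S), the natural flavanone series, and all numbered starting materials and reagents are catalogue compounds.

**Route**

Step 1
Reactants: 1 (2,4,6-trihydroxyacetophenone), 2 (prenyl bromide)
Product: 3, 1-[2,4,6-trihydroxy-3-(3-methylbut-2-en-1-yl)phenyl]ethan-1-one
Conditions: 2 (1.0 equiv), DBU (1.1 equiv), THF, 0 °C → rt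
Reagents that add atoms: prenyl bromide, CC(C)=CCBr
Why: Phenoxide C-alkylation (alkylative dearomatisation to a cyclohexadienone, then re-aromatisation) at the only type of ring C–H (C3 ≡ C5) gives a single mono-C-prenyl isomer and breaks the symmetry of the ring; O- and di-prenylated by-products are removed by chromatography.

Step 2
Reactants: 3, 4 (chloromethyl methyl ether)
Product: 5, 1-[2-hydroxy-4,6-bis(methoxymethoxy)-3-(3-methylbut-2-en-1-yl)phenyl]ethan-1-one
Conditions: MOMCl (2.2 equiv), i-Pr2NEt (3 equiv), CH2Cl2, 0 °C → rt
Reagents that add atoms: chloromethyl methyl ether, COCCl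
Why: MOM protection (Williamson-type O-alkylation) takes the non-chelated 4-OH and the less hindered ortho 6-OH, while the 2-OH wedged between prenyl and acetyl stays locked in the C=O hydrogen bond, leaving free exactly the oxygen that must become O1.

Step 3
Reactants: 5, 6 (N,N-dimethylformamide dimethyl acetal)
Product: 7, 5,7-dihydroxy-8-(3-methylbut-2-en-1-yl)-4H-chromen-4-one
Conditions: DMF-DMA (2 equiv), PhMe, 95 °C; evaporate; then 3 M HCl, MeOH, rt → 50 °C (one pot)
Reagents that add atoms: DMF-DMA, COC(OC)N(C)C (supplies C2–H)
Why: Enaminone formation at the acetyl CH3, then acid-mediated 6-endo addition–elimination by the only free ortho-OH (loss of Me2NH), closes the chromone with prenyl fixed at C8 before the same methanolic HCl cleaves both MOM acetals.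

Step 4
Reactants: 8 (4-bromophenol), 2 (prenyl bromide)
Product: 9, 4-bromo-2-(3-methylbut-2-en-1-yl)phenol
Conditions: NaH (1.05 equiv), PhMe, 0 °C; then 2 (1.0 equiv), rt
Reagents that add atoms: prenyl bromide, CC(C)=CCBr
Why: A tight sodium phenoxide ion pair in a non-polar solvent favours ortho C-alkylation over O-alkylation, and the para position is blocked by bromine.

Step 5
Reactants: 9, 10 (tetrahydroxydiboron)
Product: 11, [4-hydroxy-3-(3-methylbut-2-en-1-yl)phenyl]boronic acid
Conditions: XPhos-Pd-G2 (1 mol %), XPhos (2 mol %), B2(OH)4 (3 equiv), KOAc (3 equiv), EtOH, 80 °C; pH 5 work-up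
Reagents that add atoms: tetrahydroxydiboron, OB(O)B(O)O
Why: Miyaura-type Pd-catalysed borylation of the aryl bromide gives the free boronic acid directly; the free phenol is tolerated and the trisubstituted alkene should be inert to Pd(0)/diboron.

Step 6 (key step)
Reactants: 7, 11
Product: 12, Euchrestaflavanone A, (2S)-5,7-dihydroxy-2-[4-hydroxy-3-(3-methylbut-2-en-1-yl)phenyl]-8-(3-methylbut-2-en-1-yl)-2,3-dihydro-4H-chromen-4-one
Conditions: [RhCl(C2H4)2]2 (2.5 mol %), (S)-MeO-F12-BIPHEP (5.5 mol %), KOH (5 mol %), 11 (2.5 equiv), dioxane/H2O (10:1), 45 °C, Ar; pH 5 work-up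
Reagents that add atoms: none (the aryl group comes from reactant 11; water supplies only H)
Why: In this Hayashi–Miyaura asymmetric 1,4-addition the chiral bisphosphine–Rh–aryl species from 11 inserts the chromone C2=C3 bond on one enantioface, dearomatising the γ-pyrone and creating C2 as S (predicted by analogy with (S)-biaryl bisphosphine/Rh giving (S)-3-arylcyclohexanones; confirm by CD and use the (R)-ligand if reversed), then water protonates the Rh oxa-π-allyl; with only catalytic base the phenols stay neutral, the 5-OH···O=C4 hydrogen bond activates the enone, and the prenyl alkenes are not acceptors for aryl–Rh.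

**Compound list**
1 | 2,4,6-trihydroxyacetophenone | CC(=O)c1c(O)cc(O)cc1O | starting material
2 | prenyl bromide (1-bromo-3-methylbut-2-ene) | CC(C)=CCBr | starting material
3 | 1-[2,4,6-trihydroxy-3-(3-methylbut-2-en-1-yl)phenyl]ethan-1-one | CC(=O)c1c(O)cc(O)c(CC=C(C)C)c1O | intermediate
4 | chloromethyl methyl ether | COCCl | starting material (reagent)
5 | 1-[2-hydroxy-4,6-bis(methoxymethoxy)-3-(3-methylbut-2-en-1-yl)phenyl]ethan-1-one | CC(=O)c1c(OCOC)cc(OCOC)c(CC=C(C)C)c1O | intermediate
6 | N,N-dimethylformamide dimethyl acetal | COC(OC)N(C)C | starting material (reagent)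
7 | 5,7-dihydroxy-8-(3-methylbut-2-en-1-yl)-4H-chromen-4-one | O=c1ccoc2c(CC=C(C)C)c(O)cc(O)c12 | intermediate
8 | 4-bromophenol | Oc1ccc(Br)cc1 | starting material
9 | 4-bromo-2-(3-methylbut-2-en-1-yl)phenol | CC(C)=CCc1cc(Br)ccc1O | intermediate
10 | tetrahydroxydiboron | OB(O)B(O)O | starting material (reagent)
11 | [4-hydroxy-3-(3-methylbut-2-en-1-yl)phenyl]boronic acid | CC(C)=CCc1cc(B(O)O)ccc1O | intermediate
12 | Euchrestaflavanone A, (2S) | CC(C)=CCc1cc([C@@H]2CC(=O)c3c(O)cc(O)c(CC=C(C)C)c3O2)ccc1O | target

**Totals**
Total step count: 6. Longest linear sequence: 4 (steps 1 → 2 → 3 → 6); the boronic acid branch is 2 steps (4 → 5).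

**Three steps most likely to fail**
1. Step 6. The electron-rich chromone with an acidic 7-OH may insert slowly, the hydroxyaryl boronic acid may protodeboronate, and ee could erode by retro-oxa-Michael opening. Fallback: give up the protecting-group-free endgame. Stop step 3 before the HCl stage to keep 5,7-bis(MOM)-8-prenylchromone, arylate that non-acidic chromone with the MOM ether of 11, and remove all MOM groups with HCl/MeOH as an added final step.
2. Step 2. The second MOM group may not discriminate well between 6-OH and 2-OH, and the wrong isomer would lead to the 6-prenyl series. Fallback: set the C8 prenyl by a para-Claisen–Cope sequence instead. Make 5,7-dihydroxychromone from 1 (DMF-DMA, then HCl), protect 7-OH as MOM, O-prenylate 5-OH, rearrange with Eu(fod)3 (5-O-prenyl → C6 dienone → C8 prenyl), then cleave the MOM.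
3. Step 5. Borylation of a free, electron-rich bromophenol may give protodehalogenation, homocoupling, or a boronic acid that is hard to isolate. Fallback: replace Pd catalysis with metalation. Protect 9 as its TBS ether, carry out Br/Li exchange (n-BuLi, THF, −78 °C), quench with B(OiPr)3, and hydrolyse; the silyl group is removed in the acidic work-up or with KHF2.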